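## Retrosynthetic overview
1. The target comes from its MOM ether. Pyran C and the prenyl group on ring A both arise by aromatic Claisen chemistry on a plain 4-arylphenol (dimethylallyl ether gives prenyl, dimethylpropargyl ether gives the chromene).
2. The biaryl bond is never coupled. Ring A is grown on the benzylic carbon of ring B: 4-arylphenol ⇒ 4-arylcyclohex-2-enone (Saegusa dehydrogenation, then tautomerisation).
3. Key disconnection: 4-arylcyclohexenone ⇒ chromenylacetaldehyde (as its pyrrolidine enamine) + but-3-en-2-one, an intermolecular Michael addition followed by ring-closing aldol condensation.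
4. Chromenylacetaldehyde ⇒ chromene-6-carbaldehyde (Wittig, hydroboration, oxidation) ⇒ 3,4-dihydroxybenzaldehyde + 3-chloro-3-methylbut-1-yne.
5. Ring order: B (bought) → D (pyran on B) → A (carbocycle, then aromatised) → C (pyran on A).

Assumption: the target has no stereocentre, no stereogenic alkene and a freely rotating biaryl axis, so it is achiral and no enantiocontrol is needed.

Abbreviation: Chr = 8-(methoxymethoxy)-2,2-dimethyl-2H-chromen-6-yl.

## Route

Step 1
Reactants: 1 3,4-dihydroxybenzaldehyde; 2 3-chloro-3-methylbut-1-yne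
Product: 3 3-hydroxy-4-[(2-methylbut-3-yn-2-yl)oxy]benzaldehyde
Conditions: DBU (1.1 equiv), CuCl2·2H2O (1 mol %), MeCN, 0 °C to rt, N2
Reagents that add atoms: none
Why: The 4-OH para to the formyl group is clearly the more acidic, so one equivalent of base forms only the 4-phenoxide, which is alkylated by 2 in a copper-catalysed propargylic etherification.

Step 2
Reactants: 3 3-hydroxy-4-[(2-methylbut-3-yn-2-yl)oxy]benzaldehyde
Product: 4 3-(methoxymethoxy)-4-[(2-methylbut-3-yn-2-yl)oxy]benzaldehyde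
Conditions: MOMCl, iPr2NEt, CH2Cl2, 0 °C to rt
Reagents that add atoms: chloromethyl methyl ether (MOMCl), COCCl
Why: O-alkylation of the one remaining phenol (MOM protection) gives an acetal that withstands every basic, thermal and oxidative step up to step 15.

Step 3
Reactants: 4 3-(methoxymethoxy)-4-[(2-methylbut-3-yn-2-yl)oxy]benzaldehyde
Product: 7 8-(methoxymethoxy)-2,2-dimethyl-2H-chromene-6-carbaldehyde, via allenylphenol 5 (not isolated), via quinone methide 6 (not isolated)
Conditions: PhNEt2, 190 °C, 3 h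
Reagents that add atoms: none
Why: Aromatic propargyl Claisen rearrangement to the only free ortho carbon gives 5, a 1,5-hydrogen shift gives 6, and oxa-6π electrocyclisation closes ring D.

Step 4
Reactants: 7 8-(methoxymethoxy)-2,2-dimethyl-2H-chromene-6-carbaldehyde
Product: 8 6-ethenyl-8-(methoxymethoxy)-2,2-dimethyl-2H-chromene
Conditions: MePPh3Br, KOtBu, THF, 0 °C to rt
Reagents that add atoms: methyltriphenylphosphonium bromide, C[P+](c1ccccc1)(c1ccccc1)c1ccccc1.[Br-]
Why: Wittig methylenation of a non-enolisable aryl aldehyde is dependable and leaves the MOM ether and chromene alone.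

Step 5
Reactants: 8 6-ethenyl-8-(methoxymethoxy)-2,2-dimethyl-2H-chromene
Product: 10 2-Chr-ethan-1-ol, via B-alkyl-9-BBN adduct 9 (not isolated)
Conditions: 9-BBN-H (1.2 equiv), THF, 0 °C to rt; then NaOH, H2O2, 0 °C
Reagents that add atoms: hydrogen peroxide, OO
Why: In this Brown hydroboration–oxidation, bulky 9-BBN-H adds anti-Markovnikov to the terminal vinyl group far faster than to the hindered cis-disubstituted chromene alkene.

Step 6
Reactants: 10 2-Chr-ethan-1-ol
Product: 11 Chr-acetaldehyde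
Conditions: Dess–Martin periodinane, CH2Cl2, 0 °C to rt, 1 h; used at once
Reagents that add atoms: none
Why: Dess–Martin oxidation stops cleanly at the sensitive arylacetaldehyde under nearly neutral conditions.

Step 7
Reactants: 11 Chr-acetaldehyde; 12 but-3-en-2-one
Product: 15 4-Chr-cyclohex-2-en-1-one (racemic), via enamine 13 (not isolated), via ketoaldehyde 14 (not isolated)
Conditions: pyrrolidine (1.05 equiv), 4 Å MS, toluene, 0 °C to rt; then 12 (1.3 equiv), rt to 60 °C; then AcOH, NaOAc, H2O, 90 °C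
Reagents that add atoms: none
Why: This is the key fragment union, a Stork enamine Michael addition of 13 to 12 that avoids aldehyde self-condensation, after which hydrolysis to 14 and buffered intramolecular aldol condensation complete a Robinson annulation; the new C4 stereocentre is racemic and is erased in step 9.

Step 8
Reactants: 15 4-Chr-cyclohex-2-en-1-one
Product: 16 [(4-Chr-cyclohexa-1,5-dien-1-yl)oxy]trimethylsilane (racemic, used crude)
Conditions: LiN(iPr)2 (commercial solution, 1.2 equiv), THF, −78 °C; then Me3SiCl, −78 to 0 °C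
Reagents that add atoms: chlorotrimethylsilane, C[Si](C)(C)Cl
Why: Kinetic deprotonation at the alpha-prime carbon and O-silylation of the enolate give the cross-conjugated silyl dienol ether.

Step 9
Reactants: 16 [(4-Chr-cyclohexa-1,5-dien-1-yl)oxy]trimethylsilane
Product: 18 4-Chr-phenol, via dienone 17 (not isolated)
Conditions: Pd(OAc)2 (1.05 equiv), MeCN, rt
Reagents that add atoms: none
Why: Saegusa–Ito oxidation with divalent palladium gives the 2,5-dienone 17, whose doubly allylic and benzylic C4–H shifts at once to oxygen, so ring A aromatises and the biaryl is in place.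

Step 10
Reactants: 18 4-Chr-phenol; 2 3-chloro-3-methylbut-1-yne
Product: 19 8-(methoxymethoxy)-2,2-dimethyl-6-{4-[(2-methylbut-3-yn-2-yl)oxy]phenyl}-2H-chromene
Conditions: DBU, CuCl2·2H2O (1 mol %), MeCN, 0 °C to rt
Reagents that add atoms: none
Why: Copper-catalysed propargylic etherification works well on an unhindered monophenol, which is the only acidic site present.

Step 11
Reactants: 19 8-(methoxymethoxy)-2,2-dimethyl-6-{4-[(2-methylbut-3-yn-2-yl)oxy]phenyl}-2H-chromene
Product: 20 8-(methoxymethoxy)-2,2-dimethyl-6-{4-[(2-methylbut-3-en-2-yl)oxy]phenyl}-2H-chromene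
Conditions: H2 (1 atm), Pd/CaCO3 poisoned with Pb(OAc)2, quinoline, EtOAc, rt, stopped after 1 equiv H2
Reagents that add atoms: none
Why: Lindlar semihydrogenation reduces only the terminal alkyne, and the poisoned catalyst leaves the hindered chromene alkene untouched.

Step 12
Reactants: 20 8-(methoxymethoxy)-2,2-dimethyl-6-{4-[(2-methylbut-3-en-2-yl)oxy]phenyl}-2H-chromene
Product: 22 4-Chr-2-(3-methylbut-2-en-1-yl)phenol, via dienone 21 (not isolated)
Conditions: o-xylene, 140 °C, 12 h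
Reagents that add atoms: none
Why: Aromatic Claisen rearrangement of the 1,1-dimethylallyl ether inverts the allyl unit and delivers a linear prenyl group to one of two equivalent ortho carbons (para position blocked), after which 21 enolises.

Step 13
Reactants: 22 4-Chr-2-(3-methylbut-2-en-1-yl)phenol; 2 3-chloro-3-methylbut-1-yne
Product: 23 8-(methoxymethoxy)-2,2-dimethyl-6-{3-(3-methylbut-2-en-1-yl)-4-[(2-methylbut-3-yn-2-yl)oxy]phenyl}-2H-chromene
Conditions: DBU, CuCl2·2H2O (1 mol %), MeCN, 0 °C to rt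
Reagents that add atoms: none
Why: The same copper-catalysed propargylic etherification tolerates one ortho alkyl substituent.

Step 14
Reactants: 23 8-(methoxymethoxy)-2,2-dimethyl-6-{3-(3-methylbut-2-en-1-yl)-4-[(2-methylbut-3-yn-2-yl)oxy]phenyl}-2H-chromene
Product: 26 8-(methoxymethoxy)-2,2,2',2'-tetramethyl-8'-(3-methylbut-2-en-1-yl)-2H,2'H-6,6'-bichromene, via allenylphenol 24 (not isolated), via quinone methide 25 (not isolated)
Conditions: PhNEt2, 185 °C, 2 h
Reagents that add atoms: none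
Why: Propargyl Claisen rearrangement proceeds productively only to the single free ortho carbon, and the 1,5-hydrogen shift and oxa-6π electrocyclisation then close ring C.

Step 15
Reactants: 26 8-(methoxymethoxy)-2,2,2',2'-tetramethyl-8'-(3-methylbut-2-en-1-yl)-2H,2'H-6,6'-bichromene
Product: 27 2,2,2',2'-tetramethyl-8'-(3-methylbut-2-en-1-yl)-2H,2'H-[6,6'-bichromen]-8-ol (target)
Conditions: TsOH·H2O (0.2 equiv), MeOH, 40 °C
Reagents that add atoms: none
Why: Mild acid-catalysed transacetalisation removes the MOM group, and the prenyl group sits next to an ether oxygen rather than a free phenol, so it cannot cyclise to a chroman.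

## Compound list
1 | 3,4-dihydroxybenzaldehyde | O=Cc1ccc(O)c(O)c1 | starting material
2 | 3-chloro-3-methylbut-1-yne | C#CC(C)(C)Cl | starting material
3 | 3-hydroxy-4-[(2-methylbut-3-yn-2-yl)oxy]benzaldehyde | O=Cc1ccc(OC(C)(C)C#C)c(O)c1 | intermediate
4 | 3-(methoxymethoxy)-4-[(2-methylbut-3-yn-2-yl)oxy]benzaldehyde | O=Cc1ccc(OC(C)(C)C#C)c(OCOC)c1 | intermediate
5 | 4-hydroxy-3-(methoxymethoxy)-5-(3-methylbuta-1,2-dien-1-yl)benzaldehyde | O=Cc1cc(OCOC)c(O)c(C=C=C(C)C)c1 | intermediate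
6 | 5-(methoxymethoxy)-3-[(Z)-3-methylbut-2-en-1-ylidene]-4-oxocyclohexa-1,5-diene-1-carbaldehyde | O=CC1=C/C(=C/C=C(C)C)C(=O)C(OCOC)=C1 | intermediate
7 | 8-(methoxymethoxy)-2,2-dimethyl-2H-chromene-6-carbaldehyde | COCOc1cc(C=O)cc2c1OC(C)(C)C=C2 | intermediate
8 | 6-ethenyl-8-(methoxymethoxy)-2,2-dimethyl-2H-chromene | COCOc1cc(C=C)cc2c1OC(C)(C)C=C2 | intermediate
9 | 9-{2-[8-(methoxymethoxy)-2,2-dimethyl-2H-chromen-6-yl]ethyl}-9-borabicyclo[3.3.1]nonane | COCOc1cc(CCB2C3CCCC2CCC3)cc2c1OC(C)(C)C=C2 | intermediate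
10 | 2-[8-(methoxymethoxy)-2,2-dimethyl-2H-chromen-6-yl]ethan-1-ol | COCOc1cc(CCO)cc2c1OC(C)(C)C=C2 | intermediate
11 | [8-(methoxymethoxy)-2,2-dimethyl-2H-chromen-6-yl]acetaldehyde | COCOc1cc(CC=O)cc2c1OC(C)(C)C=C2 | intermediate
12 | but-3-en-2-one (methyl vinyl ketone) | C=CC(C)=O | starting material
13 | 1-{(E)-2-[8-(methoxymethoxy)-2,2-dimethyl-2H-chromen-6-yl]ethenyl}pyrrolidine | COCOc1cc(/C=C/N2CCCC2)cc2c1OC(C)(C)C=C2 | intermediate
14 | 2-[8-(methoxymethoxy)-2,2-dimethyl-2H-chromen-6-yl]-5-oxohexanal (racemic) | COCOc1cc(C(C=O)CCC(C)=O)cc2c1OC(C)(C)C=C2 | intermediate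
15 | 4-[8-(methoxymethoxy)-2,2-dimethyl-2H-chromen-6-yl]cyclohex-2-en-1-one (racemic) | COCOc1cc(C2CCC(=O)C=C2)cc2c1OC(C)(C)C=C2 | intermediate
16 | ({4-[8-(methoxymethoxy)-2,2-dimethyl-2H-chromen-6-yl]cyclohexa-1,5-dien-1-yl}oxy)trimethylsilane (racemic) | COCOc1cc(C2CC=C(O[Si](C)(C)C)C=C2)cc2c1OC(C)(C)C=C2 | intermediate
17 | 4-[8-(methoxymethoxy)-2,2-dimethyl-2H-chromen-6-yl]cyclohexa-2,5-dien-1-one | COCOc1cc(C2C=CC(=O)C=C2)cc2c1OC(C)(C)C=C2 | intermediate
18 | 4-[8-(methoxymethoxy)-2,2-dimethyl-2H-chromen-6-yl]phenol | COCOc1cc(-c2ccc(O)cc2)cc2c1OC(C)(C)C=C2 | intermediate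
19 | 8-(methoxymethoxy)-2,2-dimethyl-6-{4-[(2-methylbut-3-yn-2-yl)oxy]phenyl}-2H-chromene | COCOc1cc(-c2ccc(OC(C)(C)C#C)cc2)cc2c1OC(C)(C)C=C2 | intermediate
20 | 8-(methoxymethoxy)-2,2-dimethyl-6-{4-[(2-methylbut-3-en-2-yl)oxy]phenyl}-2H-chromene | COCOc1cc(-c2ccc(OC(C)(C)C=C)cc2)cc2c1OC(C)(C)C=C2 | intermediate
21 | 4-[8-(methoxymethoxy)-2,2-dimethyl-2H-chromen-6-yl]-6-(3-methylbut-2-en-1-yl)cyclohexa-2,4-dien-1-one (racemic) | COCOc1cc(C2=CC(CC=C(C)C)C(=O)C=C2)cc2c1OC(C)(C)C=C2 | intermediate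
22 | 4-[8-(methoxymethoxy)-2,2-dimethyl-2H-chromen-6-yl]-2-(3-methylbut-2-en-1-yl)phenol | COCOc1cc(-c2ccc(O)c(CC=C(C)C)c2)cc2c1OC(C)(C)C=C2 | intermediate
23 | 8-(methoxymethoxy)-2,2-dimethyl-6-{3-(3-methylbut-2-en-1-yl)-4-[(2-methylbut-3-yn-2-yl)oxy]phenyl}-2H-chromene | COCOc1cc(-c2ccc(OC(C)(C)C#C)c(CC=C(C)C)c2)cc2c1OC(C)(C)C=C2 | intermediate
24 | 4-[8-(methoxymethoxy)-2,2-dimethyl-2H-chromen-6-yl]-2-(3-methylbuta-1,2-dien-1-yl)-6-(3-methylbut-2-en-1-yl)phenol | COCOc1cc(-c2cc(CC=C(C)C)c(O)c(C=C=C(C)C)c2)cc2c1OC(C)(C)C=C2 | intermediate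
25 | 4-[8-(methoxymethoxy)-2,2-dimethyl-2H-chromen-6-yl]-2-(3-methylbut-2-en-1-yl)-6-[(Z)-3-methylbut-2-en-1-ylidene]cyclohexa-2,4-dien-1-one | COCOc1cc(C2=C/C(=C/C=C(C)C)C(=O)C(CC=C(C)C)=C2)cc2c1OC(C)(C)C=C2 | intermediate
26 | 8-(methoxymethoxy)-2,2,2',2'-tetramethyl-8'-(3-methylbut-2-en-1-yl)-2H,2'H-6,6'-bichromene | COCOc1cc(-c2cc(CC=C(C)C)c3c(c2)C=CC(C)(C)O3)cc2c1OC(C)(C)C=C2 | intermediate
27 | 2,2,2',2'-tetramethyl-8'-(3-methylbut-2-en-1-yl)-2H,2'H-[6,6'-bichromen]-8-ol (CNP0158232.0, achiral) | CC(C)=CCc1cc(-c2cc(O)c3c(c2)C=CC(C)(C)O3)cc2c1OC(C)(C)C=C2 | target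

## Summary
Total step count: 15. Longest linear sequence: 15 steps, from 1 to 27; compounds 2 and 12 are bought.

## Steps most likely to fail

**Step 1 (which catechol oxygen reacts; the catechol may also bind the copper catalyst).**
- The fallback sets out from 1 and comes back at 4. It replaces direct selectivity by a protecting-group relay.
- Compound 1 is benzylated at the more acidic 4-OH (BnCl, NaHCO3, NaI, DMF, 40 °C) to give 4-(benzyloxy)-3-hydroxybenzaldehyde F1.
- MOMCl and iPr2NEt convert this into 4-(benzyloxy)-3-(methoxymethoxy)benzaldehyde F2.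
- Hydrogenolysis (H2, Pd/C, EtOAc, rt, stopped after one equivalent) gives 4-hydroxy-3-(methoxymethoxy)benzaldehyde F3.
- This monophenol is etherified with 2 under the conditions of step 10 to give 4.

**Step 7 (sensitive arylacetaldehyde, modest nucleophilicity of the conjugated enamine, polymerisation of 12).**
- The fallback sets out from 11 and comes back at 15. It reverses the polarity of the Michael step.
- Compound 11 is alpha-methylenated by a Mannich condensation–elimination (aqueous CH2O, catalytic pyrrolidine and propionic acid, iPrOH, 45 °C) to give 2-Chr-prop-2-enal F4.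
- The soft donor ethyl acetoacetate (catalytic NaOEt, EtOH, 0 °C to rt) adds to it to give the Michael adduct ethyl 2-acetyl-4-Chr-5-oxopentanoate F5.
- This adduct closes in the same flask by aldol condensation to ethyl 5-Chr-2-oxocyclohex-3-ene-1-carboxylate F6.
- Saponification (LiOH, THF/H2O) gives 5-Chr-2-oxocyclohex-3-ene-1-carboxylic acid F7, which decarboxylates at pH 4 and 60 °C to 15.

**Step 14 (high-temperature rearrangement of a hindered ether carrying three alkenes).**
- The fallback sets out from 22, skips 23, and comes back at 26.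
- Compound 22 is heated with 3-methylbut-2-enal, PhB(OH)2 and AcOH in toluene under reflux with water removal.
- Boron-templated, ortho-selective aldol-type hydroxyalkylation gives 6-Chr-8-(3-methylbut-2-en-1-yl)-4-(2-methylprop-1-en-1-yl)-2-phenyl-4H-1,3,2-benzodioxaborinine F8.
- This fragments thermally to quinone methide 25, which electrocyclises to 26.

## Further compounds
F1 | step 1 | 4-(benzyloxy)-3-hydroxybenzaldehyde | O=Cc1ccc(OCc2ccccc2)c(O)c1
F2 | step 1 | 4-(benzyloxy)-3-(methoxymethoxy)benzaldehyde | O=Cc1ccc(OCc2ccccc2)c(OCOC)c1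
F3 | step 1 | 4-hydroxy-3-(methoxymethoxy)benzaldehyde | O=Cc1ccc(O)c(OCOC)c1
F4 | step 7 | 2-[8-(methoxymethoxy)-2,2-dimethyl-2H-chromen-6-yl]prop-2-enal | COCOc1cc(C(=C)C=O)cc2c1OC(C)(C)C=C2
F5 | step 7 | ethyl 2-acetyl-4-[8-(methoxymethoxy)-2,2-dimethyl-2H-chromen-6-yl]-5-oxopentanoate (diastereomer mixture) | CCOC(=O)C(CC(C=O)c1cc(OCOC)c2c(c1)C=CC(C)(C)O2)C(C)=O
F6 | step 7 | ethyl 5-[8-(methoxymethoxy)-2,2-dimethyl-2H-chromen-6-yl]-2-oxocyclohex-3-ene-1-carboxylate (diastereomer mixture) | CCOC(=O)C1CC(C=CC1=O)c1cc(OCOC)c2c(c1)C=CC(C)(C)O2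
F7 | step 7 | 5-[8-(methoxymethoxy)-2,2-dimethyl-2H-chromen-6-yl]-2-oxocyclohex-3-ene-1-carboxylic acid (diastereomer mixture) | OC(=O)C1CC(C=CC1=O)c1cc(OCOC)c2c(c1)C=CC(C)(C)O2
F8 | step 14 | 6-[8-(methoxymethoxy)-2,2-dimethyl-2H-chromen-6-yl]-8-(3-methylbut-2-en-1-yl)-4-(2-methylprop-1-en-1-yl)-2-phenyl-4H-1,3,2-benzodioxaborinine (racemic) | CC(C)=CCc1cc(-c2cc(OCOC)c3c(c2)C=CC(C)(C)O3)cc2c1OB(c1ccccc1)OC2C=C(C)C
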